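## Structural features

The target is a 4-methoxy-6,6-disubstituted cyclohex-2-en-1-one. The numbering used throughout is: ring carbonyl C6, quaternary C1, methylene C2, methoxy carbon C3, alkene C4=C5, side-chain carbon C8 (methyl) and benzylic C7 (acetate, 3,4,5-trimethoxyphenyl). C1 carries an allyl group and the C8–C7 chain, so three stereocentres are contiguous: C1 (R), C8 (S) and C7 (S), with C7/C8 anti. The fourth centre, C3 (R), is 1,3 to C1, and its methoxy group is cis to the C8 chain and trans to allyl. The fragile groups are the γ-methoxy enone (base can enolise it through C3–H), the benzylic acetate on an electron-rich arene (hydrolysis, ionisation) and the terminal alkene. The real difficulty is the quaternary C1, wedged between the C6 carbonyl and the tertiary C8, which must be set relative to the acyclic C8 and to C3 across the ring. The key step exploits the para relationship of the C3 oxygen and the C6 carbonyl with C4=C5 between them: these are the two termini and the central bond of a 3-hydroxy-2-pyrone diene. C1–C2 is then the double bond of a 2-substituted acrolein whose formyl carbon becomes the allyl CH2.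

## Logic of the disconnections

23 ⇒ 22 ⇒ 21: the O–acyl bond and then the O–Si bond at C7 are cut. The acetate cannot survive hydroxide, ylides or hydride, so it is put on last. The gain is one robust, bulky protecting group for the whole route; the demand is a non-basic desilylation and acylation of a hindered benzylic alcohol.

21 ⇒ 20: the O–CH3 bond at C3 is cut. The C3 oxygen is meant to arrive as a lactone oxygen, so it must be alkylated after it is set free. The demand is a methylation that does not enolise the γ-hydroxy enone.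

20 ⇒ 19 ⇒ 18: a carboxyl carbon is added back at C6 and tied to the C3 oxygen as a lactone. The C6 ketone becomes a tertiary α-hydroxy acid derivative and the ring becomes a rigid bicycle in which C3–O and C6 are necessarily cis-bridged. The demand is a lactone opening followed by oxidative decarboxylation that leaves the alkenes alone.

18 ⇒ 16 (through 17) ⇒ 13 (through 15 and 14) ⇒ 12 ⇒ 11: the terminal C=C of the allyl group and then the enol-ether C=C are cut, so the allyl CH2 becomes a formyl carbon on C1. The gain is an electron-withdrawing group on C1, which is what a cycloaddition needs. The demand is two olefinations at a neopentyl position, with the β-hydroxy aldehyde masked (12) so that basic ylides cannot trigger retro-aldol cleavage.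

11 ⇒ 9 + 10: the C1–C6 and C2–C3 bonds are cut. This removes the ring and three stereocentres at once and leaves a flat, purchasable diene and an acyclic enal. The demand is regiocontrol (oxygen-bearing terminus to C1), endo orientation of the formyl group and the correct π-face of 9 relative to C8.

9 ⇒ 8: the C1=CH2 bond is cut (methylene from a one-carbon electrophile). This gives an aldehyde whose α-carbon is a plain CH2, so C8 cannot epimerise. The demand is a mild α-methylenation.

8 ⇒ 7 ⇒ 5 ⇒ 4: functional-group changes only (aldehyde ⇐ primary alcohol ⇐ terminal alkene; silyl ether ⇐ alcohol). The vinyl group of 4 is a latent two-carbon aldehyde; the demand is anti-Markovnikov hydration.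

4 ⇒ 1 + 2: the C7–C8 bond is cut. Both side-chain stereocentres then come from one carbonyl crotylation of a purchasable aryl aldehyde. The demand is anti diastereoselectivity (E-crotyl geometry) and enantiofacial control by a chiral catalyst.

## Other disconnections considered

Alternative 1: The cut is the C1–C8 bond together with a temporary C7–O bond to the C6 oxygen. This divides the target into the quinone monoketal A1 and the propenylarene A2.
- Forward step: a Lewis or Brønsted acid ionises A1 to a methoxy-stabilised dienone cation. A2 attacks the allyl-bearing carbon through C8, and the benzylic cation at C7 is captured by the carbonyl oxygen to close the dihydrobenzofuranone A3.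
- In favour: the step is convergent. It forms quaternary C1 and the C1/C8/C7 relative configuration in one operation from two achiral, quickly made pieces, and the allyl group is present from the start. From A3, saturation of the methoxy-enol ether bond, reduction of the C4 carbonyl and acid-induced enol-ether hydrolysis with β-elimination should lead to 22, and acetylation to 23.
- Where it is equal or better: on step economy and convergence it is clearly better than the chosen plan (roughly half the steps). On relative control of C1/C8/C7 it is equal or better.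
- Against: neither partner nor the promoter is chiral, so the product would be racemic, whereas the chosen plan controls absolute configuration. The cation can also be trapped through carbon (a 5+2 mode), so periselectivity would depend on acid and temperature. C3 would have to be set later by face-selective reduction of a tetrasubstituted enol ether under remote control, whereas the bicycle of the chosen plan fixes C3 against C1. The C4 carbonyl is a surplus oxygen.
- Mechanism: a stepwise cationic process on an electron-rich arene (risk of arylation side reactions), against an anionic, hydrogen-bond-organised cycloaddition.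

Alternative 2: The cut is the C3–C4 bond.
- Forward step: under Nozaki–Hiyama–Kishi conditions (CrCl2 with catalytic NiCl2, divalent chromium as the stoichiometric reductant) the vinyl iodide of the bis-aldehyde A4 becomes a C4 vinylchromium species. This adds to one of the two oxoethyl arms to close the ring and give A5.
- In favour: the ring-closing bond creates the C3 carbinol and leaves the enone, which is exactly the target's oxidation pattern, with no bridge to excise. The reaction is chemoselective for aldehydes, so the C7 acetate could already be in place.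
- Where it is better: after A5 only O-methylation and methylenation of the spare arm would remain. On post-cyclisation step count and on protecting-group economy it is better than the chosen plan.
- Against: one event must choose between two diastereotopic arms (fixing C1) and two aldehyde faces (fixing C3). That is four outcomes, steered only by the acyclic C8/C7 unit with no rigid element, whereas the chosen plan ties C3 to C1 through a bicycle. A4 is the real cost: a quaternary carbon with two identical arms, the side chain and a (Z)-β-iodoenone that is prone to isomerisation and addition–elimination. Its assembly would probably take as many steps as the whole chosen route up to 11. CrCl2 is needed in excess, against a catalytic amine.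
- Where it is equal: the uncertainty about how C8 steers C1 is the same in both plans.

Alternative 3: The cuts are C1–C2 and C5–C6.
- Forward step: a chiral primary amine with an acid cocatalyst converts the α-branched aldehyde A6 into an enamine. This adds to the enone A7 through C1, and aldol condensation then closes the cyclohexenone A8.
- In favour and where it is better: A6 would come from 8 by one α-allylation, so the early route is shared. The allyl group is in place before the ring exists, so no formyl-to-allyl homologation is needed, and on that point it is better than the chosen plan. The reagents are cheap.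
- Where it is equal: catalyst control at C1 against the neighbouring C8 centre is the same double-stereodifferentiation problem as in the chosen plan.
- Against: A8 has the carbonyl at C4, the alkene at C5=C6 and no oxygen at C3 or C6. It would need α-oxygenation at C3 (a new centre set 1,3 to C1 without a rigid controller) and a 1,3-carbonyl transposition (epoxidation of a hindered enone beside the quaternary carbon, Wharton rearrangement, re-oxidation). That is at least six further steps on sensitive intermediates. Overall step count would be equal or worse, and the chosen plan is better on oxygenation pattern and on C3. Enamine formation from an aldehyde branched at both α and β positions is expected to be slow.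

Key step: step 6

Assumption 1: in step 1 the (S)-configured phosphoric acid is taken to deliver the crotyl group to the Si face of 1 (1S alcohol); if the sense is the reverse, the (R)-acid is used and nothing else changes.

Assumption 2: 10, 2 and both pseudoenantiomeric cinchona catalysts are treated as purchasable.

Abbreviations in names: Ar = 3,4,5-trimethoxyphenyl; TBS = tert-butyl(dimethyl)silyl; TMS = trimethylsilyl; SC = the (1S,2S)-1-(TBS-oxy)-1-Ar-propan-2-yl chain (attached through C8; C7 is the benzylic carbon).

## Route

Step 1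
Reactants: 1 3,4,5-trimethoxybenzaldehyde; 2 (E)-crotylboronic acid pinacol ester
Product: 4 (1S,2S)-2-methyl-1-Ar-but-3-en-1-ol, via O-pinacolboryl ether 3 (not isolated)
Conditions: 2 (1.2 equiv), (S)-TRIP [(S)-3,3'-bis(2,4,6-triisopropylphenyl)-1,1'-binaphthyl-2,2'-diyl hydrogen phosphate] (5 mol%), 4 Å MS, toluene, −30 °C; aqueous work-up
Reagents that add atoms: none
Why: Chiral phosphoric acid-catalysed crotylboration, a reaction type that works best with aromatic aldehydes; the closed chair transition state with the aryl group equatorial turns the E-crotyl geometry into the anti C7/C8 relationship, and the catalyst selects the Si face of 1 to set C7 as S.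

Step 2
Reactants: 4 (1S,2S)-2-methyl-1-Ar-but-3-en-1-ol
Product: 5 TBS ether of 4, tert-butyl(dimethyl){[(1S,2S)-2-methyl-1-Ar-but-3-en-1-yl]oxy}silane
Conditions: TBSOTf, 2,6-lutidine, CH2Cl2, −78 → 0 °C
Reagents that add atoms: tert-butyldimethylsilyl trifluoromethanesulfonate, CC(C)(C)[Si](C)(C)OS(=O)(=O)C(F)(F)F
Why: Standard silylation of a secondary benzylic alcohol with a silyl triflate and a hindered base; no stereocentre is touched, and the TBS group later survives ylides, hydroxide and Pb(OAc)4 and is the bulky element at C7 in the cycloaddition.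

Step 3
Reactants: 5 TBS ether of 4
Product: 7 (3S,4S)-4-(TBS-oxy)-3-methyl-4-Ar-butan-1-ol, via B-alkyl-9-borabicyclononane 6 (not isolated)
Conditions: 9-BBN, THF, 0 °C → rt; then 3 M NaOH, 30% H2O2, 0 °C → rt
Reagents that add atoms: 9-borabicyclo[3.3.1]nonane, B1C2CCCC1CCC2 (boron and ring carbons of 6 only); hydrogen peroxide, OO (hydroxyl oxygen of 7)
Why: Anti-Markovnikov hydroboration–oxidation; 9-BBN places boron on the terminal carbon of the monosubstituted alkene and alkaline peroxide replaces it by hydroxyl, while silyl ether and arene are inert.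

Step 4
Reactants: 7 (3S,4S)-4-(TBS-oxy)-3-methyl-4-Ar-butan-1-ol
Product: 8 (3S,4S)-4-(TBS-oxy)-3-methyl-4-Ar-butanal
Conditions: TEMPO (10 mol%), PhI(OAc)2, CH2Cl2, rt
Reagents that add atoms: none
Why: Oxoammonium-catalysed oxidation of a primary alcohol that stops at the aldehyde; the α-carbon is a CH2 group, so the β-stereocentre C8 cannot epimerise.

Step 5
Reactants: 8 (3S,4S)-4-(TBS-oxy)-3-methyl-4-Ar-butanal
Product: 9 (3S,4S)-4-(TBS-oxy)-3-methyl-2-methylidene-4-Ar-butanal (anti)
Conditions: 37% aq. CH2O, pyrrolidine (10 mol%), propionic acid (10 mol%), i-PrOH, 45 °C; used promptly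
Reagents that add atoms: formaldehyde, C=O
Why: Amine/acid-catalysed α-methylenation (Mannich condensation through the enamine, then elimination of the amine); C8 is not part of the enamine, and prompt use limits dimerisation and double-bond migration of the 2-substituted acrolein.

Step 6
Reactants: 9 (3S,4S)-4-(TBS-oxy)-3-methyl-2-methylidene-4-Ar-butanal; 10 3-hydroxy-2H-pyran-2-one
Product: 11 (1R,4S,5S)-4-hydroxy-3-oxo-5-SC-2-oxabicyclo[2.2.2]oct-7-ene-5-carbaldehyde (formyl endo)
Conditions: 10 (1.5 equiv), 9-O-(9-phenanthryl)cupreidine or its cupreine pseudoenantiomer (10 mol%, the matched one), EtOAc, 0 °C → rt; Et3N (20 mol%), CH2Cl2 as achiral reference run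
Reagents that add atoms: none
Why: The amine deprotonates the 3-hydroxyl of 10 to an ammonium oxidopyrone, an electron-rich diene whose nucleophilic terminus is pyrone C6, while the catalyst's hydrogen-bond donor holds the formyl oxygen of 9. The reaction is an asynchronous normal-demand (4+2) cycloaddition in which pyrone C6 bonds first to the methylene carbon (C2–C3 bond) and the oxido-bearing pyrone C3 then bonds to the fully substituted α-carbon (C1–C6 bond); in the stepwise limit it is a vinylogous Michael addition followed by a 6-(enolexo)-exo-trig aldol closure. The closest known reaction type is the amine- and cinchona-catalysed Diels–Alder reaction of 3-hydroxy-2-pyrones with acrylates, enones and α-substituted acrylonitriles. The one ring closed is the six-membered carbocycle, formed by intermolecular cycloaddition as a 2-oxabicyclo[2.2.2]octene with the lactone as the bridge. C3 and C6 are tied to each other by suprafacial addition across the planar pyrone, and their absolute sense is the choice of pyrone face, which the chiral amine controls. C1 relative to the bicycle follows from the endo formyl group (under the diene, hydrogen-bonded to the catalyst), which puts the bulky C8 chain exo beneath the flat lactone bridge and therefore cis to the C3 oxygen. C1 relative to C8 needs bonding to the Re face at C2 of 9, the face anti to the silyloxybenzyl group when C8–H eclipses C=CH2; since the rotamer with C8–H eclipsing the C–CHO bond would expose the other face, this acyclic bias is judged small and the matched catalyst pseudoenantiomer is relied on to impose the face. Regiochemistry (oxido terminus to the α-carbon) follows from the polarisation of both partners, so the selectivities that must be secured are endo and π-facial.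

Step 7
Reactants: 11 (1R,4S,5S)-4-hydroxy-3-oxo-5-SC-2-oxabicyclo[2.2.2]oct-7-ene-5-carbaldehyde
Product: 12 (1R,4S,5S)-3-oxo-5-SC-4-(TMS-oxy)-2-oxabicyclo[2.2.2]oct-7-ene-5-carbaldehyde
Conditions: TMSOTf, 2,6-lutidine, CH2Cl2, −78 °C
Reagents that add atoms: trimethylsilyl trifluoromethanesulfonate, C[Si](C)(C)OS(=O)(=O)C(F)(F)F
Why: Silylation of the tertiary hydroxyl; it blocks the retro-aldol cleavage of the C1–C6 bond that an alkoxide β to the formyl group could undergo under the basic ylide of step 8, and the aldehyde has no α-hydrogen to be enol-silylated.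

Step 8
Reactants: 12 (1R,4S,5S)-3-oxo-5-SC-4-(TMS-oxy)-2-oxabicyclo[2.2.2]oct-7-ene-5-carbaldehyde
Product: 13 (1R,4S,8S)-8-(2-methoxyethenyl)-8-SC-4-(TMS-oxy)-2-oxabicyclo[2.2.2]oct-5-en-3-one (E/Z mixture)
Conditions: Ph3P(CH2OMe)Cl, KHMDS, THF, 0 °C; then 12, −78 → 0 °C
Reagents that add atoms: (methoxymethyl)triphenylphosphonium chloride, COC[P+](c1ccccc1)(c1ccccc1)c1ccccc1.[Cl-]
Why: Wittig olefination with the methoxymethylene ylide (one-carbon homologation); the aldehyde is far more electrophilic than the lactone, and the enol-ether geometry is irrelevant because the double bond is hydrolysed next.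

Step 9
Reactants: 13 (1R,4S,8S)-8-(2-methoxyethenyl)-8-SC-4-(TMS-oxy)-2-oxabicyclo[2.2.2]oct-5-en-3-one
Product: 16 lactol (cyclic hemiacetal between the C6 hydroxyl and the new formyl group; mixture of anomers), via hydroxy enol ether 14 (not isolated), via cyclic methyl acetal 15 (not isolated)
Conditions: TsOH·H2O (0.2 equiv), acetone–H2O (10:1), rt
Reagents that add atoms: water, O (hemiacetal hydroxyl oxygen of 16)
Why: Aqueous acid first cleaves the labile tertiary TMS ether; C-protonation of the enol ether then gives an oxocarbenium ion that the freed neighbouring hydroxyl traps in a 5-exo closure to the cyclic methyl acetal, and acetal hydrolysis (loss of methanol, addition of water to the cyclic oxocarbenium ion) leaves the five-membered lactol. The hindered benzylic TBS ether should survive catalytic acid at room temperature.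

Step 10
Reactants: 16 lactol
Product: 18 (1R,4S,8R)-4-hydroxy-8-(prop-2-en-1-yl)-8-SC-2-oxabicyclo[2.2.2]oct-5-en-3-one, via open hydroxy aldehyde 17 (not isolated)
Conditions: Ph3PCH3Br (4 equiv), KOt-Bu (3.8 equiv), THF, 0 °C → rt
Reagents that add atoms: methyltriphenylphosphonium bromide, C[P+](c1ccccc1)(c1ccccc1)c1ccccc1.[Br-]
Why: Wittig methylenation of a lactol through its ring-opened hydroxy aldehyde tautomer, a standard operation; the alkoxide is now γ to the carbonyl group and cannot fragment by retro-aldol cleavage, and the formyl-to-allyl homologation is complete.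

Step 11
Reactants: 18 (1R,4S,8R)-4-hydroxy-8-(prop-2-en-1-yl)-8-SC-2-oxabicyclo[2.2.2]oct-5-en-3-one
Product: 20 (4R,6R)-4-hydroxy-6-(prop-2-en-1-yl)-6-SC-cyclohex-2-en-1-one, via hydroxy acid 19 (not isolated)
Conditions: LiOH·H2O, THF–H2O, 0 °C → rt; AcOH to pH 6–7, concentrate, toluene azeotrope; Pb(OAc)4, CH2Cl2–MeOH, −20 → 0 °C
Reagents that add atoms: lithium hydroxide, [Li+].[OH-] (carboxyl oxygen of 19 only; no reagent atom other than hydrogen stays in 20)
Why: Saponification opens the strained bridged lactone to the trans-1,4-dihydroxy carboxylate; lead tetraacetate then effects oxidative decarboxylation of the tertiary α-hydroxy acid through a cyclic lead ester. The resulting C6 ketone is conjugated with the existing C4=C5 bond, and C1 and C3 are untouched.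

Step 12
Reactants: 20 (4R,6R)-4-hydroxy-6-(prop-2-en-1-yl)-6-SC-cyclohex-2-en-1-one
Product: 21 (4R,6R)-4-methoxy-6-(prop-2-en-1-yl)-6-SC-cyclohex-2-en-1-one
Conditions: MeI (excess), Ag2O, 4 Å MS, MeCN, rt, dark
Reagents that add atoms: iodomethane, CI
Why: Purdie-type O-methylation under near-neutral conditions, chosen because alkoxide bases would remove C3–H of the γ-hydroxy enone and isomerise it to the 1,4-dione; the C3–O bond is not broken, so configuration is retained.

Step 13
Reactants: 21 (4R,6R)-4-methoxy-6-(prop-2-en-1-yl)-6-SC-cyclohex-2-en-1-one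
Product: 22 (4R,6R)-6-[(1S,2S)-1-hydroxy-1-Ar-propan-2-yl]-4-methoxy-6-(prop-2-en-1-yl)cyclohex-2-en-1-one
Conditions: HF·pyridine, pyridine, THF, 0 °C → rt
Reagents that add atoms: none
Why: Fluoride-mediated desilylation under buffered, non-basic conditions, so the γ-methoxy enone is not enolised and C7 keeps its configuration (only the Si–O bond is cleaved).

Step 14
Reactants: 22 (4R,6R)-6-[(1S,2S)-1-hydroxy-1-Ar-propan-2-yl]-4-methoxy-6-(prop-2-en-1-yl)cyclohex-2-en-1-one
Product: 23 (1S,2S)-2-[(1R,5R)-5-methoxy-2-oxo-1-(prop-2-en-1-yl)cyclohex-3-en-1-yl]-1-Ar-propyl acetate (target, CNP0236985.2)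
Conditions: Ac2O, pyridine, DMAP (cat.), CH2Cl2, 0 °C → rt
Reagents that add atoms: acetic anhydride, CC(=O)OC(C)=O
Why: DMAP-catalysed acylation of the secondary benzylic alcohol with retention at C7; the mild base does not affect the enone.

## Compound list

1 | 3,4,5-trimethoxybenzaldehyde | COc1cc(C=O)cc(OC)c1OC | starting material
2 | (E)-crotylboronic acid pinacol ester, 2-[(2E)-but-2-en-1-yl]-4,4,5,5-tetramethyl-1,3,2-dioxaborolane | C/C=C/CB1OC(C)(C)C(C)(C)O1 | starting material
3 | 2-{[(1S,2S)-2-methyl-1-Ar-but-3-en-1-yl]oxy}-4,4,5,5-tetramethyl-1,3,2-dioxaborolane | C=C[C@H](C)[C@H](OB1OC(C)(C)C(C)(C)O1)c2cc(OC)c(OC)c(OC)c2 | intermediate (not isolated)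
4 | (1S,2S)-2-methyl-1-Ar-but-3-en-1-ol | C=C[C@H](C)[C@H](O)c1cc(OC)c(OC)c(OC)c1 | intermediate
5 | tert-butyl(dimethyl){[(1S,2S)-2-methyl-1-Ar-but-3-en-1-yl]oxy}silane | C=C[C@H](C)[C@H](O[Si](C)(C)C(C)(C)C)c1cc(OC)c(OC)c(OC)c1 | intermediate
6 | 9-[(3S,4S)-4-(TBS-oxy)-3-methyl-4-Ar-butyl]-9-borabicyclo[3.3.1]nonane | B1(CC[C@H](C)[C@H](O[Si](C)(C)C(C)(C)C)c3cc(OC)c(OC)c(OC)c3)C2CCCC1CCC2 | intermediate (not isolated)
7 | (3S,4S)-4-(TBS-oxy)-3-methyl-4-Ar-butan-1-ol | OCC[C@H](C)[C@H](O[Si](C)(C)C(C)(C)C)c1cc(OC)c(OC)c(OC)c1 | intermediate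
8 | (3S,4S)-4-(TBS-oxy)-3-methyl-4-Ar-butanal | O=CC[C@H](C)[C@H](O[Si](C)(C)C(C)(C)C)c1cc(OC)c(OC)c(OC)c1 | intermediate
9 | (3S,4S)-4-(TBS-oxy)-3-methyl-2-methylidene-4-Ar-butanal | C=C(C=O)[C@H](C)[C@H](O[Si](C)(C)C(C)(C)C)c1cc(OC)c(OC)c(OC)c1 | intermediate
10 | 3-hydroxy-2H-pyran-2-one | O=C1OC=CC=C1O | starting material
11 | (1R,4S,5S)-4-hydroxy-3-oxo-5-SC-2-oxabicyclo[2.2.2]oct-7-ene-5-carbaldehyde (formyl endo) | O=C[C@]1([C@H](C)[C@H](O[Si](C)(C)C(C)(C)C)c3cc(OC)c(OC)c(OC)c3)C[C@H]2OC(=O)[C@]1(O)C=C2 | intermediate
12 | (1R,4S,5S)-3-oxo-5-SC-4-(TMS-oxy)-2-oxabicyclo[2.2.2]oct-7-ene-5-carbaldehyde | O=C[C@]1([C@H](C)[C@H](O[Si](C)(C)C(C)(C)C)c3cc(OC)c(OC)c(OC)c3)C[C@H]2OC(=O)[C@]1(O[Si](C)(C)C)C=C2 | intermediate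
13 | (1R,4S,8S)-8-(2-methoxyethenyl)-8-SC-4-(TMS-oxy)-2-oxabicyclo[2.2.2]oct-5-en-3-one (E/Z mixture) | COC=C[C@]1([C@H](C)[C@H](O[Si](C)(C)C(C)(C)C)c3cc(OC)c(OC)c(OC)c3)C[C@H]2OC(=O)[C@]1(O[Si](C)(C)C)C=C2 | intermediate
14 | (1R,4S,8S)-4-hydroxy-8-(2-methoxyethenyl)-8-SC-2-oxabicyclo[2.2.2]oct-5-en-3-one (E/Z mixture) | COC=C[C@]1([C@H](C)[C@H](O[Si](C)(C)C(C)(C)C)c3cc(OC)c(OC)c(OC)c3)C[C@H]2OC(=O)[C@]1(O)C=C2 | intermediate (not isolated)
15 | cyclic methyl acetal (2-methoxytetrahydrofuran fused across the carbinol bridgehead and the quaternary carbon; anomer mixture) | COC1C[C@]2([C@H](C)[C@H](O[Si](C)(C)C(C)(C)C)c4cc(OC)c(OC)c(OC)c4)C[C@H]3OC(=O)[C@]2(O1)C=C3 | intermediate (not isolated)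
16 | lactol of 17 (2-hydroxytetrahydrofuran fused across the carbinol bridgehead and the quaternary carbon; anomer mixture) | OC1C[C@]2([C@H](C)[C@H](O[Si](C)(C)C(C)(C)C)c4cc(OC)c(OC)c(OC)c4)C[C@H]3OC(=O)[C@]2(O1)C=C3 | intermediate
17 | 2-[(1R,4S,8S)-4-hydroxy-3-oxo-8-SC-2-oxabicyclo[2.2.2]oct-5-en-8-yl]acetaldehyde | O=CC[C@]1([C@H](C)[C@H](O[Si](C)(C)C(C)(C)C)c3cc(OC)c(OC)c(OC)c3)C[C@H]2OC(=O)[C@]1(O)C=C2 | intermediate (not isolated)
18 | (1R,4S,8R)-4-hydroxy-8-(prop-2-en-1-yl)-8-SC-2-oxabicyclo[2.2.2]oct-5-en-3-one | C=CC[C@]1([C@H](C)[C@H](O[Si](C)(C)C(C)(C)C)c3cc(OC)c(OC)c(OC)c3)C[C@H]2OC(=O)[C@]1(O)C=C2 | intermediate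
19 | (1S,4R,6R)-1,4-dihydroxy-6-(prop-2-en-1-yl)-6-SC-cyclohex-2-ene-1-carboxylic acid (lithium salt in the flask) | C=CC[C@]1([C@H](C)[C@H](O[Si](C)(C)C(C)(C)C)c2cc(OC)c(OC)c(OC)c2)C[C@@H](O)C=C[C@@]1(O)C(=O)O | intermediate (not isolated)
20 | (4R,6R)-4-hydroxy-6-(prop-2-en-1-yl)-6-SC-cyclohex-2-en-1-one | C=CC[C@]1([C@H](C)[C@H](O[Si](C)(C)C(C)(C)C)c2cc(OC)c(OC)c(OC)c2)C[C@@H](O)C=CC1=O | intermediate
21 | (4R,6R)-4-methoxy-6-(prop-2-en-1-yl)-6-SC-cyclohex-2-en-1-one | C=CC[C@]1([C@H](C)[C@H](O[Si](C)(C)C(C)(C)C)c2cc(OC)c(OC)c(OC)c2)C[C@@H](OC)C=CC1=O | intermediate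
22 | (4R,6R)-6-[(1S,2S)-1-hydroxy-1-Ar-propan-2-yl]-4-methoxy-6-(prop-2-en-1-yl)cyclohex-2-en-1-one | C=CC[C@]1([C@H](C)[C@H](O)c2cc(OC)c(OC)c(OC)c2)C[C@@H](OC)C=CC1=O | intermediate
23 | (1S,2S)-2-[(1R,5R)-5-methoxy-2-oxo-1-(prop-2-en-1-yl)cyclohex-3-en-1-yl]-1-Ar-propyl acetate | C=CC[C@]1([C@H](C)[C@H](OC(C)=O)c2cc(OC)c(OC)c(OC)c2)C[C@@H](OC)C=CC1=O | target

## Step count and least certain steps

Total: 14 steps. Longest linear sequence: 14 steps (1 → 23); 2 and 10 enter as purchased materials at steps 1 and 6. Five steps lead to the cycloaddition precursor 9 and eight follow the key step.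

Step 6 (key step). What is most likely to go wrong is a slow cycloaddition at the congested, 2-branched enal. During it the amine can isomerise 9 (γ-deprotonation at C8 to the conjugated 2-methyl-2-enal, which erases C8), and the β-hydroxy aldehyde adduct can revert by retro-aldol/retro-Michael cleavage. In addition, π-facial discrimination by the acyclic C8 centre is intrinsically weak, because two rotamers expose opposite faces, so selectivity rests entirely on the catalyst.

The fallback moves the dienophile to the acrylate oxidation level, the class for which amine-catalysed facial control is best documented. It sets out from 9: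
- Chlorite oxidation (NaClO2, NaH2PO4, 2-methyl-2-butene, t-BuOH–H2O) should give the 2-methylidene carboxylic acid F1.
- Coupling with ethanethiol (DCC, DMAP, CH2Cl2, 0 °C) should give the S-ethyl thioester F2. Its γ-hydrogen is much less acidic than that of the enal.
- The same amine-catalysed cycloaddition with 10 should give the bicyclic thioester adduct F3, a β-hydroxy thioester that resists retro-aldol cleavage.
- Fukuyama reduction (Et3SiH, Pd/C, acetone, rt) should convert the thioester into the aldehyde without touching the lactone, returning to the route at 11.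

Step 8. The most likely failure is incomplete olefination. The formyl group sits on a quaternary carbon between the silylated carbinol and the branched C8, and the bulky, basic ylide may instead add to the strained lactone carbonyl or strip the TMS group and so open the way to retro-aldol cleavage.

The fallback sets out from 12 and builds the two-carbon arm by methylenation and hydroboration instead:
- The small ylide from Ph3PCH3Br/KOt-Bu should give the 8-vinyl lactone F4.
- 9-BBN in THF should add to the terminal alkene in preference to the bridged cis-alkene and give the alkylborane F5 (not isolated). Buffered oxidation (NaBO3·4H2O) should give the 8-(2-hydroxyethyl) lactone F6.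
- TEMPO/PhI(OAc)2 oxidation should give the TMS-protected oxoethyl lactone F7.
- TsOH in aqueous acetone should remove the TMS group and close the lactol, returning to the route at 16.

Step 11. The most likely failure is re-closure of the lactone when the carboxylate is neutralised, since hydroxyl and carboxyl are held cis on the ring. Pb(OAc)4 would then meet the lactone and not the α-hydroxy acid, and slow decarboxylation would let the allylic alcohol be oxidised.

The fallback sets out from 18 and replaces hydrolysis by reduction:
- LiAlH4 (THF, 0 °C) should give the 1-(hydroxymethyl)cyclohex-2-ene-1,4-diol F8, which cannot re-lactonise.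
- NaIO4 (THF–H2O) should cleave the tertiary/primary 1,2-diol to the ketone, returning to the route at 20.

Step 12. The most likely failure is base-induced isomerisation of the γ-hydroxy enone (dienolate formation through C3–H, leading to the 1,4-dione) or decomposition during a slow alkylation at the allylic carbinol.

The fallback sets out from 18 and methylates before the enone exists:
- Methanolysis of the lactone (K2CO3, MeOH, 0 °C) should give the methyl dihydroxy ester F9.
- MeI/Ag2O should methylate the unhindered secondary allylic hydroxyl and leave the tertiary α-hydroxy ester alone, giving the methyl 1-hydroxy-4-methoxy ester F10.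
- LiOH should give the 1-hydroxy-4-methoxy acid F11 (not isolated), which can no longer lactonise. Pb(OAc)4 decarboxylation then gives the enone directly, returning to the route at 21.

## Further compounds

F1 | step 6 | (3S,4S)-4-(TBS-oxy)-3-methyl-2-methylidene-4-Ar-butanoic acid | C=C(C(=O)O)[C@H](C)[C@H](O[Si](C)(C)C(C)(C)C)c1cc(OC)c(OC)c(OC)c1
F2 | step 6 | S-ethyl (3S,4S)-4-(TBS-oxy)-3-methyl-2-methylidene-4-Ar-butanethioate | C=C(C(=O)SCC)[C@H](C)[C@H](O[Si](C)(C)C(C)(C)C)c1cc(OC)c(OC)c(OC)c1
F3 | step 6 | S-ethyl (1R,4S,5S)-4-hydroxy-3-oxo-5-SC-2-oxabicyclo[2.2.2]oct-7-ene-5-carbothioate | CCSC(=O)[C@]1([C@H](C)[C@H](O[Si](C)(C)C(C)(C)C)c3cc(OC)c(OC)c(OC)c3)C[C@H]2OC(=O)[C@]1(O)C=C2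
F4 | step 8 | (1R,4S,8S)-8-ethenyl-8-SC-4-(TMS-oxy)-2-oxabicyclo[2.2.2]oct-5-en-3-one | C=C[C@]1([C@H](C)[C@H](O[Si](C)(C)C(C)(C)C)c3cc(OC)c(OC)c(OC)c3)C[C@H]2OC(=O)[C@]1(O[Si](C)(C)C)C=C2
F5 | step 8 | 9-{2-[(1R,4S,8R)-3-oxo-8-SC-4-(TMS-oxy)-2-oxabicyclo[2.2.2]oct-5-en-8-yl]ethyl}-9-borabicyclo[3.3.1]nonane | B1(CC[C@]2([C@H](C)[C@H](O[Si](C)(C)C(C)(C)C)c4cc(OC)c(OC)c(OC)c4)C[C@H]3OC(=O)[C@]2(O[Si](C)(C)C)C=C3)C5CCCC1CCC5
F6 | step 8 | (1R,4S,8R)-8-(2-hydroxyethyl)-8-SC-4-(TMS-oxy)-2-oxabicyclo[2.2.2]oct-5-en-3-one | OCC[C@]1([C@H](C)[C@H](O[Si](C)(C)C(C)(C)C)c3cc(OC)c(OC)c(OC)c3)C[C@H]2OC(=O)[C@]1(O[Si](C)(C)C)C=C2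
F7 | step 8 | 2-[(1R,4S,8S)-3-oxo-8-SC-4-(TMS-oxy)-2-oxabicyclo[2.2.2]oct-5-en-8-yl]acetaldehyde | O=CC[C@]1([C@H](C)[C@H](O[Si](C)(C)C(C)(C)C)c3cc(OC)c(OC)c(OC)c3)C[C@H]2OC(=O)[C@]1(O[Si](C)(C)C)C=C2
F8 | step 11 | (1S,4R,6R)-1-(hydroxymethyl)-6-(prop-2-en-1-yl)-6-SC-cyclohex-2-ene-1,4-diol | C=CC[C@]1([C@H](C)[C@H](O[Si](C)(C)C(C)(C)C)c2cc(OC)c(OC)c(OC)c2)C[C@@H](O)C=C[C@@]1(O)CO
F9 | step 12 | methyl (1S,4R,6R)-1,4-dihydroxy-6-(prop-2-en-1-yl)-6-SC-cyclohex-2-ene-1-carboxylate | C=CC[C@]1([C@H](C)[C@H](O[Si](C)(C)C(C)(C)C)c2cc(OC)c(OC)c(OC)c2)C[C@@H](O)C=C[C@@]1(O)C(=O)OC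
F10 | step 12 | methyl (1S,4R,6R)-1-hydroxy-4-methoxy-6-(prop-2-en-1-yl)-6-SC-cyclohex-2-ene-1-carboxylate | C=CC[C@]1([C@H](C)[C@H](O[Si](C)(C)C(C)(C)C)c2cc(OC)c(OC)c(OC)c2)C[C@@H](OC)C=C[C@@]1(O)C(=O)OC
F11 | step 12 | (1S,4R,6R)-1-hydroxy-4-methoxy-6-(prop-2-en-1-yl)-6-SC-cyclohex-2-ene-1-carboxylic acid | C=CC[C@]1([C@H](C)[C@H](O[Si](C)(C)C(C)(C)C)c2cc(OC)c(OC)c(OC)c2)C[C@@H](OC)C=C[C@@]1(O)C(=O)O
A1 | alternative 1 | 2-allyl-4,4,5-trimethoxycyclohexa-2,5-dien-1-one (quinone monoketal) | C=CCC1=CC(OC)(OC)C(OC)=CC1=O
A2 | alternative 1 | (E)-isoelemicin, 1,2,3-trimethoxy-5-[(1E)-prop-1-en-1-yl]benzene | C/C=C/c1cc(OC)c(OC)c(OC)c1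
A3 | alternative 1 | 3a-allyl-5-methoxy-3-methyl-2-Ar-3,3a-dihydro-1-benzofuran-6(2H)-one (2,3-trans, methyl anti to allyl) | C=CC[C@@]12[C@H](C)[C@@H](c3cc(OC)c(OC)c(OC)c3)OC1=CC(=O)C(OC)=C2
A4 | alternative 2 | (1S,2S)-6-iodo-2-methyl-4-oxo-3,3-bis(2-oxoethyl)-1-Ar-hex-5-en-1-yl acetate, (Z)-β-iodoenone bis-aldehyde | O=CCC(CC=O)([C@H](C)[C@H](OC(C)=O)c1cc(OC)c(OC)c(OC)c1)C(=O)/C=C\I
A5 | alternative 2 | (1S,2S)-2-[(1S,5R)-5-hydroxy-2-oxo-1-(2-oxoethyl)cyclohex-3-en-1-yl]-1-Ar-propyl acetate | O=CC[C@]1([C@H](C)[C@H](OC(C)=O)c2cc(OC)c(OC)c(OC)c2)C[C@@H](O)C=CC1=O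
A6 | alternative 3 | (3S,4S)-4-(TBS-oxy)-3-methyl-2-(prop-2-en-1-yl)-4-Ar-butanal (C2 epimer mixture) | C=CCC(C=O)[C@H](C)[C@H](O[Si](C)(C)C(C)(C)C)c1cc(OC)c(OC)c(OC)c1
A7 | alternative 3 | but-3-en-2-one (methyl vinyl ketone) | C=CC(C)=O
A8 | alternative 3 | 4-(prop-2-en-1-yl)-4-SC-cyclohex-2-en-1-one, target configuration at the quaternary carbon | C=CC[C@]1([C@H](C)[C@H](O[Si](C)(C)C(C)(C)C)c2cc(OC)c(OC)c(OC)c2)CCC(=O)C=C1
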